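The quinone ring of irisoquin C carries its nonadecyl chain on C3 and oxygen on the two meta carbons C1 and C5, the 5-alkylresorcinol signature of a folded tetraketide. Everything rests on cutting ring bond C2–C3: the carbocycle is made from an open-chain methyl 3,5,7-trioxo ester whose C7 ketone bears the chain. A single weak-base aldol, dehydration and enolisation cascade closes the six-membered ring and delivers the alkylresorcylate in one operation. The ester is then removed, and the oxygens on C2 and C4 flanking the chain are added late by two quinone-level oxidations.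

Key step: step 3

Remark: the side chain is taken as the unbranched nonadecyl (C19) chain of the SMILES; 2 and 4 are drawn as keto tautomers although they are largely enolised; locants C1–C7 in steps 2 and 3 are those of the hexacosanoate chain of 4 (C1 = ester carbon); the target has no stereocentre.

Step 1
Reactants: 1 dehydroacetic acid (3-acetyl-4-hydroxy-6-methyl-2H-pyran-2-one)
Product: 2 methyl 3,5-dioxohexanoate
Conditions: Mg(OMe)2 (2 equiv), MeOH, reflux; then cold 2 M HCl
Reagents that add atoms: magnesium dimethoxide Mg(OMe)2, [Mg+2].[O-]C.[O-]C (source of the OMe group, in exchange with the solvent methanol, CO)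
Why: Lactone methanolysis followed by retro-Claisen deacetylation, in which methoxide opens the pyranone and cleaves the acetyl group as methyl acetate while the magnesium chelate of the 3,5-diketo ester protects it from recyclisation until the acidic quench.

Step 2
Reactants: 2 methyl 3,5-dioxohexanoate; 3 methyl icosanoate
Product: 4 methyl 3,5,7-trioxohexacosanoate
Conditions: 2 (2 equiv), LiN(iPr)2 (6.2 equiv), THF, 0 °C; then 3 (1 equiv), 0 °C to rt; cold 2 M HCl quench, crude 4 used at once
Reagents that add atoms: none
Why: Claisen-type C-acylation of a 1,3,5-tricarbonyl trianion, which should react at its last-formed and most nucleophilic terminal carbanion (C6 of 2) with the ester carbonyl of 3, the second equivalent of trianion taking up the newly acidic proton of the product so that 3 is fully consumed.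

Step 3
Reactants: 4 methyl 3,5,7-trioxohexacosanoate
Product: 6 methyl 2,4-dihydroxy-6-nonadecylbenzoate, via cyclic aldol adduct 5 (not isolated)
Conditions: NaOAc (5 equiv), MeOH/THF, rt to 45 °C; then 1 M HCl
Reagents that add atoms: none
Why: Acetate reversibly enolises the polycarbonyl chain, C2 (as the C2=C3 enol or enolate) adds to the chain-bearing C7 ketone to give β-hydroxy ketone 5, and E1cB loss of water across C6–C7 followed by enolisation of the C3 and C5 carbonyls gives the benzene ring, which makes the sequence irreversible. The closest known reaction type is the biomimetic aldol aromatisation of 3,5,7-triketo esters to β-resorcylates, an intramolecular aldol condensation. The one ring formed, the six-membered carbocycle C2–C7, closes in the favoured 6-(enolendo)-exo-trig mode, since the reacting enol double bond C2=C3 lies inside the new ring and the carbonyl oxygen outside it. No stereocentre is created in 6, the two transient ones of 5 being erased on aromatisation. The step needs C2-to-C7 aldol closure rather than C6-to-C1 Claisen closure or O-cyclisation to pyranones: C4 and C6 are the more acidic methylenes, but C2 is the only enolisable carbon that can reach a ketone through a six-membered transition state, and that ketone is far more electrophilic than the methyl ester. A weak buffered base cannot drive methoxide loss from the ester, and the absence of strong acid or dehydrating agents keeps the enol oxygens from closing pyranone rings.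

Step 4
Reactants: 6 methyl 2,4-dihydroxy-6-nonadecylbenzoate
Product: 7 methyl 2-hydroxy-4-methoxy-6-nonadecylbenzoate
Conditions: MeI (1.1 equiv), K2CO3 (1.1 equiv), acetone, rt to 40 °C
Reagents that add atoms: iodomethane, CI
Why: Williamson ether synthesis, selective because the 4-hydroxyl (para to the ester) is the more acidic and freely accessible phenol, whereas the 2-hydroxyl is held in a hydrogen bond to the ester carbonyl and stays unreactive with one equivalent of mild base.

Step 5
Reactants: 7 methyl 2-hydroxy-4-methoxy-6-nonadecylbenzoate
Product: 9 3-methoxy-5-nonadecylphenol, via carboxylic acid 8 (not isolated)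
Conditions: KOH (10 equiv), 1,4-dioxane/H2O, reflux; then 6 M HCl to pH 1, reflux until gas evolution stops
Reagents that add atoms: none
Why: Saponification followed by acid-promoted protodecarboxylation, since the hindered ester yields to hot aqueous KOH and the free acid 8, whose ipso carbon is activated by the ortho hydroxyl and the para methoxyl, should lose CO2 on heating in acid as orsellinic-type acids do.

Step 6
Reactants: 9 3-methoxy-5-nonadecylphenol
Product: 10 2-methoxy-6-nonadecyl-1,4-benzoquinone
Conditions: (KSO3)2NO (2.5 equiv), aq. KH2PO4, Aliquat 336 (methyltrioctylammonium chloride, cat.), CH2Cl2, rt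
Reagents that add atoms: potassium nitrosodisulfonate (KSO3)2NO, [K+].[K+].[O]N(S(=O)(=O)[O-])S(=O)(=O)[O-]
Why: Teuber oxidation, in which one nitrosodisulfonate radical abstracts the phenolic hydrogen, a second couples through oxygen at the unsubstituted para carbon (the one between methoxyl and chain) and loss of imidodisulfonate gives the para-quinone, a conversion established for 3-methoxy-5-alkylphenols.

Step 7
Reactants: 10 2-methoxy-6-nonadecyl-1,4-benzoquinone
Product: 11 5-methoxy-3-nonadecylbenzene-1,2,4-triyl triacetate
Conditions: Ac2O, H2SO4 (cat.), rt to 40 °C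
Reagents that add atoms: acetic anhydride, CC(=O)OC(C)=O
Why: Thiele–Winstein acetoxylation, in which the acid-activated quinone takes up acetate in a conjugate sense at C5, the free carbon beside the chain and para to the methoxyl carbon (C3 is the electron-rich β-carbon of a vinylogous ester and should stay untouched), and the resulting hydroquinone is acetylated in the same flask.

Step 8
Reactants: 11 5-methoxy-3-nonadecylbenzene-1,2,4-triyl triacetate
Product: 13 irisoquin C (2-hydroxy-5-methoxy-3-nonadecyl-1,4-benzoquinone), via triol 12 (not isolated)
Conditions: H2SO4 (cat.), MeOH/THF, 60 °C, N2; then aq. KH2PO4/K2HPO4 (pH 7), EtOAc, air, rt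
Reagents that add atoms: none
Why: Acid-catalysed transesterification should strip the three acetyl groups as methyl acetate, and the electron-rich hydroxyhydroquinone 12 is then autoxidised by air to the hydroxy-para-quinone, the only para-quinone available because the carbon para to the third hydroxyl carries the methyl ether.

Compound list
1 | dehydroacetic acid (3-acetyl-4-hydroxy-6-methyl-2H-pyran-2-one) | CC(=O)C1=C(O)C=C(C)OC1=O | starting material
2 | methyl 3,5-dioxohexanoate | CC(=O)CC(=O)CC(=O)OC | intermediate
3 | methyl icosanoate | CCCCCCCCCCCCCCCCCCCC(=O)OC | starting material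
4 | methyl 3,5,7-trioxohexacosanoate | CCCCCCCCCCCCCCCCCCCC(=O)CC(=O)CC(=O)CC(=O)OC | intermediate
5 | methyl 2-hydroxy-2-nonadecyl-4,6-dioxocyclohexane-1-carboxylate (transient mixture of stereoisomers, both stereocentres erased in the same step) | CCCCCCCCCCCCCCCCCCCC1(O)CC(=O)CC(=O)C1C(=O)OC | intermediate (not isolated)
6 | methyl 2,4-dihydroxy-6-nonadecylbenzoate | CCCCCCCCCCCCCCCCCCCc1cc(O)cc(O)c1C(=O)OC | intermediate
7 | methyl 2-hydroxy-4-methoxy-6-nonadecylbenzoate | CCCCCCCCCCCCCCCCCCCc1cc(OC)cc(O)c1C(=O)OC | intermediate
8 | 2-hydroxy-4-methoxy-6-nonadecylbenzoic acid | CCCCCCCCCCCCCCCCCCCc1cc(OC)cc(O)c1C(=O)O | intermediate (not isolated)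
9 | 3-methoxy-5-nonadecylphenol | CCCCCCCCCCCCCCCCCCCc1cc(O)cc(OC)c1 | intermediate
10 | 2-methoxy-6-nonadecyl-1,4-benzoquinone | CCCCCCCCCCCCCCCCCCCC1=CC(=O)C=C(OC)C1=O | intermediate
11 | 5-methoxy-3-nonadecylbenzene-1,2,4-triyl triacetate | CCCCCCCCCCCCCCCCCCCc1c(OC(C)=O)c(OC(C)=O)cc(OC)c1OC(C)=O | intermediate
12 | 5-methoxy-3-nonadecylbenzene-1,2,4-triol | CCCCCCCCCCCCCCCCCCCc1c(O)c(O)cc(OC)c1O | intermediate (not isolated)
13 | irisoquin C (2-hydroxy-5-methoxy-3-nonadecylcyclohexa-2,5-diene-1,4-dione) | CCCCCCCCCCCCCCCCCCCC1=C(O)C(=O)C=C(OC)C1=O | target

Total step count: 8. Longest linear sequence: 8 steps (1 to 13; methyl icosanoate 3 enters at step 2).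

Steps most likely to fail

Step 3: ring closure may take the Claisen course onto the ester, the enol oxygens may close pyranone rings, or the sequence may stall before dehydration. The fallback sets out from 3 and comes back at 6, replacing the aldol aromatisation by annulation and dehydrogenation. Compound 3 is reduced to icosanal F1 (iBu2AlH, CH2Cl2, −78 °C). Wittig olefination with 1-(triphenylphosphoranylidene)propan-2-one should give (E)-tricos-3-en-2-one F2. Dimethyl malonate and NaOMe in refluxing MeOH should effect Michael addition and Dieckmann-type closure in one pot to methyl 2-hydroxy-6-nonadecyl-4-oxocyclohex-2-ene-1-carboxylate F3. Br2 in DMF (0 to 80 °C) should then aromatise it by bromination and loss of HBr to 6.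

Step 2: proton transfer from the α-methylene of the ester to the strongly basic trianion may outrun acylation, and the product may cyclise during the quench. The fallback sets out from 3 and comes back at 4, with the ester end masked until the last moment. Compound 3 is converted into N-methoxy-N-methylicosanamide F4 (MeNH(OMe)·HCl, iPrMgCl, THF, −10 °C). 2,2-Dimethyl-6-(2-oxopropyl)-4H-1,3-dioxin-4-one F5 is prepared from commercial 2,2,6-trimethyl-4H-1,3-dioxin-4-one (LiN(SiMe3)2, then acetyl chloride). Its dianion (LiN(iPr)2, THF, −78 °C) is acylated at the terminal methyl by F4 to give 6-(2,4-dioxotricosyl)-2,2-dimethyl-4H-1,3-dioxin-4-one F6. Heating F6 in toluene containing methanol (110 °C) should expel acetone and deliver 4 by methanol capture of the opened ring.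

Step 7: acetate may add at the wrong ring carbon, the methoxyl may be displaced under the strong acid, or the deactivated methoxyquinone may react sluggishly and decompose. The fallback sets out from 10 and comes back at 13. Nucleophilic epoxidation (H2O2, Na2CO3, aq. THF, 0 °C) of the more electron-poor, chain-bearing double bond should give racemic 3-methoxy-1-nonadecyl-7-oxabicyclo[4.1.0]hept-3-ene-2,5-dione F7. Brief treatment with cold conc. H2SO4 should open the oxirane at the tertiary carbon and enolise it to the hydroxyquinone 13, as in the classical conversion of quinone epoxides into hydroxyquinones.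

Further compounds
F1 | step 3 | icosanal | CCCCCCCCCCCCCCCCCCCC=O
F2 | step 3 | (E)-tricos-3-en-2-one | CCCCCCCCCCCCCCCCCCC/C=C/C(C)=O
F3 | step 3 | methyl 2-hydroxy-6-nonadecyl-4-oxocyclohex-2-ene-1-carboxylate (racemic, 1,6-trans drawn; configuration immaterial) | CCCCCCCCCCCCCCCCCCC[C@@H]1CC(=O)C=C(O)[C@H]1C(=O)OC
F4 | step 2 | N-methoxy-N-methylicosanamide | CCCCCCCCCCCCCCCCCCCC(=O)N(C)OC
F5 | step 2 | 2,2-dimethyl-6-(2-oxopropyl)-4H-1,3-dioxin-4-one | CC(=O)CC1=CC(=O)OC(C)(C)O1
F6 | step 2 | 6-(2,4-dioxotricosyl)-2,2-dimethyl-4H-1,3-dioxin-4-one | CCCCCCCCCCCCCCCCCCCC(=O)CC(=O)CC1=CC(=O)OC(C)(C)O1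
F7 | step 7 | 3-methoxy-1-nonadecyl-7-oxabicyclo[4.1.0]hept-3-ene-2,5-dione (racemic, cis-fused oxirane, one enantiomer drawn) | CCCCCCCCCCCCCCCCCCC[C@]12O[C@H]1C(=O)C=C(OC)C2=O
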